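All runs were generated by integration with constants of no real substance, noise included.

At 15 h I read a flask charged with 0.10 M of substrate, so I ask how many half-lives of its approach to rest fit into that time. Amounts are fractions of the substrate charged.

| flask | substrate | remark | time |
|---|---|---|---|
| south-west | 0.14 M | run made earlier |  |
| north-east | 0.22 M | run made earlier |  |
| flask | 0.10 M |  | 15 h |

| run | time / h | substrate / % | target / % | isomer of the product A / % |
|---|---|---|---|---|
| south-west | 0.667 | 65.4 | 5.5 | 26.0 |
| south-west | 1.33 | 44.9 | 8.1 | 42.9 |
| south-west | 2.50 | 29.3 | 9.3 | 54.2 |
| south-west | 5.00 | 22.4 | 10.8 | 62.5 |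
| south-west | 10.0 | 24.0 | 7.8 | 59.8 |
| north-east | 0.833 | 58.6 | 6.9 | 30.5 |
| north-east | 2.50 | 29.0 | 7.8 | 54.2 |
| north-east | 4.00 | 24.5 | 8.4 | 57.8 |
| north-east | 6.00 | 22.0 | 8.6 | 60.9 |
| north-east | 10.0 | 24.3 | 7.5 | 62.4 |

(standard deviation of a reading: 1 percentage point)

- the state of affairs at 15 h: stopped, and by what, or still going (it is still moving / forward and back rates have come level / all of the substrate has reacted)
- share of the substrate used up at 15 h
- target at 15 h, in percent of the substrate charged
- isomer of the product A at 15 h, in percent of the substrate charged

- the numbers in the tables scatter by 1 percentage point (one standard deviation)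
- the reaction counts as stopped when no species that holds the substrate changes by six tenths of a point or more over the second half of the time

Two settings can be turned. The first is the charge: by hand, a first-order approach keeps its half-life at any charge, so the curve in fractions would not move. The readings agree: at 2.50 h the south-west run holds 29.3% substrate and the north-east run 29.0%, a gap of 0.3 percentage points, smaller than the scatter of 1 point. I therefore take the same curve for this flask, though its charge lies below both.

The second is the time: by hand, more time adds nothing once the flask rests. The south-west run reads 22.4% substrate at 5.00 h and 24.0% at 10.0 h, so it rests with substrate present. I average the last two readings of each run and measure the gap to that plateau: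

plateau of substrate = 23.2%

gap = 76.8% at the start, 21.7% at 1.33 h

half-life read from these = 0.730 h

half-lives elapsed = 15 h / 0.730 h = 20.6

This count, the time of reading over the half-life of the approach, is what I carry. By this count the substrate in this flask has 0.062 points left to move from 7.50 h on, less than the scatter. So I commit to a stop at equilibrium (thermodynamic control), with 76.8% of the substrate used up. The same late readings average 8.68% target and 61.4% isomer of the product A.

The forecast says forward and back rates have come level, with 76.5% used up, 61% isomer of the product A and 8% target, which is lower than my figure, and holds that “by 15 h the approach is long finished”.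

The flask gives: forward and back rates have come level, with 77.8% used up, 9.10% target and 61.3% isomer of the product A.

    substrate ⇌ target (K = 0.410, k = 0.232 h⁻¹)
    target ⇌ isomer of the product C (K = 0.289, k = 0.352 h⁻¹)
    isomer of the product A ⇌ isomer of the product B (K = 0.0782, k = 0.871 h⁻¹)
    target → over-reaction product (k = 9.92 × 10⁻⁵ h⁻¹)
    target ⇌ isomer of the product A (K = 6.73, k = 2.29 h⁻¹)
    isomer of the product B ⇌ substrate (k = 2.80 h⁻¹)

The conversion comes within a twentieth of its value at 3.30 h, which is shorter than the 15 h of reading and takes 4.52 of the 20.6 half-lives I counted. The half-lives after that leave the substrate at 22.3% at 7.50 h and 22.2% at 15.0 h, and at 150 h, ten times as long, the conversion stands at 77.8%. A neighbour flask charged with 0.17 M of substrate and read at the same time has, by my count, again 20.6 half-lives behind it, and it stands at 77.8% used up, 9.10% target and 61.3% isomer of the product A.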